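The target is numbered as a bicyclo[3.2.1]octane: C1 prenyl bridgehead, C5 methyl bridgehead, C8 bridging ketone. The cyclopentanone ring C1–C7–C6–C5–C8 is carved out of the cyclohexanone ring of a bicyclo[3.3.1]nonane. In that precursor a CMe2 carbon still sits between C5 and C6, and C6 carries an equatorial benzenesulfonate. The C–O bond is antiperiplanar to the C5–CMe2 ring bond, so ionisation triggers a Wagner–Meerwein shift. C5 moves to C6 with inversion, six ring atoms become five, and the expelled CMe2 cation takes up water. The feature exploited is the C5–C6–C(CH3)2OH array, a tertiary carbinol next to a quaternary bridgehead. One Sharpless epoxide desymmetrises a prochiral cyclohexadiene and sets all configuration.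

Key step: step 11

Remark on the chemistry: the β-triketone of the target exists as rapidly interconverting enol tautomers, and the route delivers this mixture, written as the tautomer of the target structure. The bicyclo[3.3.1]nonane intermediates are numbered as follows:
- C1: bridgehead that receives the methyl group
- C2–C4: enone bridge
- C5: prenyl bridgehead
- C6: CH2
- C7: oxygenated CH
- C8: CMe2
- C9: one-carbon bridge

Step 1
Reactants: 1 3-methylbut-2-en-1-ol (prenol)
Product: 2 [(2R)-3,3-dimethyloxiran-2-yl]methanol
Conditions: Ti(OiPr)4 (cat.), D-(−)-diisopropyl tartrate (cat.), t-BuOOH, 4 Å molecular sieves, CH2Cl2, −20 °C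
Reagents that add atoms: tert-butyl hydroperoxide, CC(C)(C)OO
Why: Sharpless asymmetric epoxidation of a primary allylic alcohol, in which the D-(−)-tartrate titanium catalyst delivers oxygen to one face of the trisubstituted alkene and sets the (R) centre that later becomes C6 of the target.

Step 2
Reactants: 2 [(2R)-3,3-dimethyloxiran-2-yl]methanol
Product: 3 (2S)-2-(bromomethyl)-3,3-dimethyloxirane
Conditions: CBr4, PPh3, 2,6-lutidine, CH2Cl2, −10 °C
Reagents that add atoms: carbon tetrabromide, BrC(Br)(Br)Br
Why: Appel reaction, an SN2 exchange at the primary carbinol carbon that leaves the neighbouring epoxide centre untouched (the descriptor becomes S only because bromine changes the priorities).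

Step 3
Reactants: 4 1,5-dimethoxycyclohexa-1,4-diene
Product: 6 1,5-dimethoxy-6-(3-methylbut-2-en-1-yl)cyclohexa-1,4-diene, via 6-lithiodiene 5 (not isolated)
Conditions: t-BuLi, THF, −78 °C; then prenyl bromide, −78 to 0 °C
Reagents that add atoms: 1-bromo-3-methylbut-2-ene (prenyl bromide), CC(C)=CCBr
Why: Deprotonation of the doubly allylic C6 methylene flanked by the two methoxy-bearing carbons gives a pentadienyl-type anion that undergoes SN2 alkylation at C6 by the allylic bromide.

Step 4
Reactants: 6 1,5-dimethoxy-6-(3-methylbut-2-en-1-yl)cyclohexa-1,4-diene; 3 (2S)-2-(bromomethyl)-3,3-dimethyloxirane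
Product: 8 (2R)-2-{[2,6-dimethoxy-1-(3-methylbut-2-en-1-yl)cyclohexa-2,5-dien-1-yl]methyl}-3,3-dimethyloxirane, via lithiated prenyl diene 7 (not isolated)
Conditions: t-BuLi, THF, −78 to −40 °C; then 3, −78 °C to 23 °C
Reagents that add atoms: none
Why: The same deprotonation and SN2 alkylation sequence attacks the primary C–Br carbon of 3 faster than its hindered epoxide carbons and creates a quaternary carbon that is not yet stereogenic because its two ring branches are identical.

Step 5
Reactants: 8 (2R)-2-{[2,6-dimethoxy-1-(3-methylbut-2-en-1-yl)cyclohexa-2,5-dien-1-yl]methyl}-3,3-dimethyloxirane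
Product: 10 (1S,5S,7R,9R)-4,9-dimethoxy-8,8-dimethyl-5-(3-methylbut-2-en-1-yl)-7,9-epoxybicyclo[3.3.1]non-3-ene (tricyclic mixed ketal), via silyloxy oxocarbenium ion 9 (not isolated)
Conditions: TMSOTf (20 mol %), 2,6-lutidine, CH2Cl2, −78 °C
Reagents that add atoms: none
Why: Lewis acid-promoted epoxide-opening carbocyclisation (6-endo-tet attack of an enol ether carbon on the tertiary epoxide carbon, anti to the C–O bond), in which only one of the two diastereotopic enol ethers reaches the epoxide through a chair-like array with the C7 oxygen equatorial, so the single epoxide centre fixes C1 and C5, and after a chair-to-boat flip the C7 oxygen traps ion 9, fixes C9 and returns the silyl triflate.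

Step 6
Reactants: 10 tricyclic mixed ketal
Product: 11 (1R,5S,7R,9R)-4,9-dimethoxy-8,8-dimethyl-5-(3-methylbut-2-en-1-yl)-7,9-epoxybicyclo[3.3.1]non-3-en-2-one
Conditions: Rh2(cap)4 (dirhodium tetracaprolactamate, 1 mol %), t-BuOOH, K2CO3, CH2Cl2, 23 °C
Reagents that add atoms: tert-butyl hydroperoxide, CC(C)(C)OO
Why: Radical allylic C–H oxidation by a tert-butylperoxyl chain, which should prefer the ring methylene activated by the electron-rich enol ether over the allylic positions of the prenyl group and gives the vinylogous ester.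

Step 7
Reactants: 11 ketal enone
Product: 12 (1R,5S,7R)-7-hydroxy-4-methoxy-8,8-dimethyl-5-(3-methylbut-2-en-1-yl)bicyclo[3.3.1]non-3-ene-2,9-dione (7-OH exo, equatorial)
Conditions: p-TsOH·H2O (10 mol %), aqueous THF, 23 °C
Reagents that add atoms: water, O
Why: Acid-catalysed ketal hydrolysis, driven by release of the strained oxygen bridge and mild enough for the hindered vinylogous methyl ester, touches no stereocentre and lets the carbocycle relax to the chair in which the C7 hydroxyl is equatorial.

Step 8
Reactants: 12 hydroxy dione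
Product: 13 (1R,5S,7R)-4-methoxy-8,8-dimethyl-5-(3-methylbut-2-en-1-yl)-2,9-dioxobicyclo[3.3.1]non-3-en-7-yl benzenesulfonate
Conditions: PhSO2Cl, DMAP, pyridine, CH2Cl2, 0 to 40 °C
Reagents that add atoms: benzenesulfonyl chloride, O=S(=O)(Cl)c1ccccc1
Why: O-sulfonylation with retention at C7, routine for equatorial neopentylic carbinols, installs a leaving group that has no acidic hydrogen and can undergo neither anti elimination nor SN2 displacement during the next two steps.

Step 9
Reactants: 13 benzenesulfonate
Product: 15 (1R,5S,7R)-4-methoxy-1,8,8-trimethyl-5-(3-methylbut-2-en-1-yl)-2,9-dioxobicyclo[3.3.1]non-3-en-7-yl benzenesulfonate, via bridgehead organolithium 14 (not isolated)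
Conditions: LDA, THF, −78 °C; then MeI, −78 to −40 °C
Reagents that add atoms: iodomethane, CI
Why: Bridgehead lithiation and alkylation, a known reaction of enol ethers of bicyclo[3.3.1]nonane-2,4,9-triones, removes the C1–H flanked by the C2 and C9 carbonyl groups and methylates the pyramidal, configurationally locked carbanion with retention.

Step 10
Reactants: 15 bridgehead-methylated benzenesulfonate
Product: 17 (1S,5S,7R)-4-methoxy-1,8,8-trimethyl-5-(3-methylbut-2-en-1-yl)-3-(2-methylpropanoyl)-2,9-dioxobicyclo[3.3.1]non-3-en-7-yl benzenesulfonate, via C3 vinyllithium 16 (not isolated)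
Conditions: LiTMP, THF, −78 °C; then isobutyryl chloride, −78 °C
Reagents that add atoms: 2-methylpropanoyl chloride (isobutyryl chloride), CC(C)C(=O)Cl
Why: Vinylic lithiation of the β-methoxy enone at C3 by the hindered amide base followed by C-acylation of the vinyllithium, again a known reaction of this ring system, creates no stereocentre (the C1 descriptor changes only through priorities).

Step 11
Reactants: 17 fully substituted bicyclo[3.3.1]nonenyl benzenesulfonate
Product: 19 (1S,5S,7R)-7-(2-hydroxypropan-2-yl)-4-methoxy-1-methyl-5-(3-methylbut-2-en-1-yl)-3-(2-methylpropanoyl)bicyclo[3.2.1]oct-3-ene-2,8-dione, via tertiary cation 18 (not isolated)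
Conditions: 2,6-lutidine, aqueous CF3CH2OH (water-rich), 80 °C
Reagents that add atoms: water, O
Why: In the numbering of 17, ionisation of the equatorial C7 benzenesulfonate is assisted by the antiperiplanar C1–C8 ring bond, so C1 migrates from C8 to C7 as the sulfonate leaves, the cyclohexanone ring C1–C8–C7–C6–C5–C9 shrinks to the cyclopentanone ring C1–C7–C6–C5–C9, and the expelled tertiary cation 18 is trapped by water. The closest known reaction type is the Wagner–Meerwein ring contraction of equatorial 2,2-dimethylcyclohexyl sulfonates, familiar from the ring A contraction of 4,4-dimethyl-3β-sulfonyloxy triterpenoids. The five-membered ring is closed by this concerted 1,2-alkyl shift through a three-centre transition state and not by an external ring closure, and the skeleton changes from bicyclo[3.3.1] to bicyclo[3.2.1] with the six-membered enone ring untouched. The only stereocentre that changes is C7, which is inverted stereospecifically by rear-side attack of C1 so that the new side chain stands exo, syn to the carbonyl bridge, while C1 migrates with retention and C5 is not involved. The step needs migration of C1 in preference to methyl shift, hydride shift, elimination and substitution, and the substrate secures this because both methyl groups and all neighbouring hydrogens are gauche to the leaving group, the other antiperiplanar bond (C5–C6) would leave a primary cation, and the rear side of C7 lies inside the cage where no solvent can reach. A water-rich, strongly ionising and buffered medium should favour capture of 18 by water over proton loss or attack by the prenyl double bond.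

Step 12
Reactants: 19 ring-contracted methyl enol ether
Product: 21 (1R,5R,6R)-4-hydroxy-6-(2-hydroxypropan-2-yl)-5-methyl-1-(3-methylbut-2-en-1-yl)-3-(2-methylpropanoyl)bicyclo[3.2.1]oct-3-ene-2,8-dione (target), via lithium enolate 20 (not isolated)
Conditions: LiCl, DMSO, 120 °C; then dilute aqueous HCl
Reagents that add atoms: none
Why: Nucleophilic O-demethylation under Krapcho-type conditions (SN2 attack of chloride on the methyl group of the doubly activated enol ether) frees the β-triketone without acid or base strong enough to harm the tertiary alcohol, the prenyl group or the strained bridging ketone.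

Compound list
1 | 3-methylbut-2-en-1-ol (prenol) | CC(C)=CCO | starting material
2 | [(2R)-3,3-dimethyloxiran-2-yl]methanol | OC[C@H]1OC1(C)C | intermediate
3 | (2S)-2-(bromomethyl)-3,3-dimethyloxirane | BrC[C@H]1OC1(C)C | intermediate
4 | 1,5-dimethoxycyclohexa-1,4-diene | COC1=CCC=C(OC)C1 | starting material
5 | 6-lithio-1,5-dimethoxycyclohexa-1,4-diene (not isolated) | [Li]C1C(OC)=CCC=C1OC | intermediate
6 | 1,5-dimethoxy-6-(3-methylbut-2-en-1-yl)cyclohexa-1,4-diene | COC1=CCC=C(OC)C1CC=C(C)C | intermediate
7 | 6-lithio-1,5-dimethoxy-6-(3-methylbut-2-en-1-yl)cyclohexa-1,4-diene (not isolated) | [Li]C1(CC=C(C)C)C(OC)=CCC=C1OC | intermediate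
8 | (2R)-2-{[2,6-dimethoxy-1-(3-methylbut-2-en-1-yl)cyclohexa-2,5-dien-1-yl]methyl}-3,3-dimethyloxirane | COC1=CCC=C(OC)C1(CC=C(C)C)C[C@H]2OC2(C)C | intermediate
9 | bicyclic C9 methyl oxocarbenium ion with 7-exo trimethylsilyloxy group (not isolated) | COC1=CC[C@H]2C(C)(C)[C@H](O[Si](C)(C)C)C[C@]1(CC=C(C)C)C2=[O+]C | intermediate
10 | (1S,5S,7R,9R)-4,9-dimethoxy-8,8-dimethyl-5-(3-methylbut-2-en-1-yl)-7,9-epoxybicyclo[3.3.1]non-3-ene | COC1=CC[C@H]2C(C)(C)[C@H]3C[C@]1(CC=C(C)C)[C@]2(OC)O3 | intermediate
11 | (1R,5S,7R,9R)-4,9-dimethoxy-8,8-dimethyl-5-(3-methylbut-2-en-1-yl)-7,9-epoxybicyclo[3.3.1]non-3-en-2-one | COC1=CC(=O)[C@H]2C(C)(C)[C@H]3C[C@]1(CC=C(C)C)[C@]2(OC)O3 | intermediate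
12 | (1R,5S,7R)-7-hydroxy-4-methoxy-8,8-dimethyl-5-(3-methylbut-2-en-1-yl)bicyclo[3.3.1]non-3-ene-2,9-dione | COC1=CC(=O)[C@H]2C(C)(C)[C@H](O)C[C@]1(CC=C(C)C)C2=O | intermediate
13 | (1R,5S,7R)-4-methoxy-8,8-dimethyl-5-(3-methylbut-2-en-1-yl)-2,9-dioxobicyclo[3.3.1]non-3-en-7-yl benzenesulfonate | COC1=CC(=O)[C@H]2C(C)(C)[C@H](OS(=O)(=O)c3ccccc3)C[C@]1(CC=C(C)C)C2=O | intermediate
14 | C1 bridgehead organolithium of 13 (not isolated) | COC1=CC(=O)[C@@]2([Li])C(C)(C)[C@H](OS(=O)(=O)c3ccccc3)C[C@]1(CC=C(C)C)C2=O | intermediate
15 | (1R,5S,7R)-4-methoxy-1,8,8-trimethyl-5-(3-methylbut-2-en-1-yl)-2,9-dioxobicyclo[3.3.1]non-3-en-7-yl benzenesulfonate | COC1=CC(=O)[C@@]2(C)C(C)(C)[C@H](OS(=O)(=O)c3ccccc3)C[C@]1(CC=C(C)C)C2=O | intermediate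
16 | C3 vinyllithium of 15 (not isolated) | COC1=C([Li])C(=O)[C@@]2(C)C(C)(C)[C@H](OS(=O)(=O)c3ccccc3)C[C@]1(CC=C(C)C)C2=O | intermediate
17 | (1S,5S,7R)-4-methoxy-1,8,8-trimethyl-5-(3-methylbut-2-en-1-yl)-3-(2-methylpropanoyl)-2,9-dioxobicyclo[3.3.1]non-3-en-7-yl benzenesulfonate | COC1=C(C(=O)C(C)C)C(=O)[C@@]2(C)C(C)(C)[C@H](OS(=O)(=O)c3ccccc3)C[C@]1(CC=C(C)C)C2=O | intermediate
18 | ring-contracted 2-propyl cation on the exo face of the bicyclo[3.2.1]octenedione (not isolated) | CC(C)=CC[C@@]12C[C@@H]([C+](C)C)[C@@](C)(C1=O)C(=O)C(C(=O)C(C)C)=C2OC | intermediate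
19 | (1S,5S,7R)-7-(2-hydroxypropan-2-yl)-4-methoxy-1-methyl-5-(3-methylbut-2-en-1-yl)-3-(2-methylpropanoyl)bicyclo[3.2.1]oct-3-ene-2,8-dione | CC(C)=CC[C@@]12C[C@@H](C(C)(C)O)[C@@](C)(C1=O)C(=O)C(C(=O)C(C)C)=C2OC | intermediate
20 | lithium enolate of the target (not isolated) | CC(C)=CC[C@@]12C[C@@H](C(C)(C)O)[C@@](C)(C1=O)C(=O)C(C(=O)C(C)C)=C2[O-].[Li+] | intermediate
21 | (1R,5R,6R)-4-hydroxy-6-(2-hydroxypropan-2-yl)-5-methyl-1-(3-methylbut-2-en-1-yl)-3-(2-methylpropanoyl)bicyclo[3.2.1]oct-3-ene-2,8-dione | CC(C)=CC[C@@]12C[C@@H](C(C)(C)O)[C@@](C)(C1=O)C(O)=C(C(=O)C(C)C)C2=O | target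

Total step count: 12. Longest linear sequence: 11 (steps 1, 2 and 4 to 12).

Steps most likely to fail

1. Step 11.
   - What may go wrong: the migrating carbon C1 carries two carbonyl groups, so its ring bond is a weak donor and assisted ionisation may be too slow. Unassisted ionisation followed by methyl migration or proton loss could then compete.
   - Fallback: it sets out from 17 and makes the migrating carbon electron-richer before the ring contraction. The doubly activated enol ether is first hydrolysed by addition and elimination with aqueous LiOH in dioxane at moderate temperature. This gives the free β-triketone benzenesulfonate F1.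
   - Its lithium salt places an electron-rich enolate directly next to C1. Heating that salt in a water-rich medium should bring about the same stereospecific 1,2-shift and hydration, and after acidification the sequence comes back to the route at 21.

2. Step 9.
   - What may go wrong: the amide bases of steps 9 and 10 may attack the sulfonate (at sulfur or by ortho-lithiation), or lithiation may occur at C3 in competition with C1.
   - Fallback: it sets out from 12 and carries the C7 oxygen as a silyl ether, installing the leaving group only at the end.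
   - TESOTf and 2,6-lutidine give the triethylsilyl ether F2. LDA and MeI give the bridgehead-methylated silyl ether F3. LiTMP and isobutyryl chloride give the C3-acylated silyl ether F4. HF·pyridine liberates the C7 alcohol F5. Sulfonylation with PhSO2Cl, DMAP and pyridine comes back to the route at 17.

3. Step 6.
   - What may go wrong: hydrogen abstraction at the allylic positions of the prenyl group, or over-oxidation, may compete with oxidation of the ring methylene.
   - Fallback: it sets out from 8 and changes the order of events. The ring CH2 of 8 is doubly allylic to two enol ethers and far weaker than any prenyl C–H. It is oxidised first with Rh2(cap)4 and t-BuOOH to the cross-conjugated dienone epoxide F6.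
   - The TMSOTf-promoted epoxide-opening cyclisation is then run on F6 with the vinylogous ester carbon as nucleophile. The same chair-like group selection applies, and the sequence comes back to the route at 11.

Further compounds
F1 | step 11 | (1S,5S,7R)-4-hydroxy-1,8,8-trimethyl-5-(3-methylbut-2-en-1-yl)-3-(2-methylpropanoyl)-2,9-dioxobicyclo[3.3.1]non-3-en-7-yl benzenesulfonate | OC1=C(C(=O)C(C)C)C(=O)[C@@]2(C)C(C)(C)[C@H](OS(=O)(=O)c3ccccc3)C[C@]1(CC=C(C)C)C2=O
F2 | step 9 | (1R,5S,7R)-4-methoxy-8,8-dimethyl-5-(3-methylbut-2-en-1-yl)-7-(triethylsilyloxy)bicyclo[3.3.1]non-3-ene-2,9-dione | COC1=CC(=O)[C@H]2C(C)(C)[C@H](O[Si](CC)(CC)CC)C[C@]1(CC=C(C)C)C2=O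
F3 | step 9 | (1R,5S,7R)-4-methoxy-1,8,8-trimethyl-5-(3-methylbut-2-en-1-yl)-7-(triethylsilyloxy)bicyclo[3.3.1]non-3-ene-2,9-dione | COC1=CC(=O)[C@@]2(C)C(C)(C)[C@H](O[Si](CC)(CC)CC)C[C@]1(CC=C(C)C)C2=O
F4 | step 9 | (1S,5S,7R)-4-methoxy-1,8,8-trimethyl-5-(3-methylbut-2-en-1-yl)-3-(2-methylpropanoyl)-7-(triethylsilyloxy)bicyclo[3.3.1]non-3-ene-2,9-dione | COC1=C(C(=O)C(C)C)C(=O)[C@@]2(C)C(C)(C)[C@H](O[Si](CC)(CC)CC)C[C@]1(CC=C(C)C)C2=O
F5 | step 9 | (1S,5S,7R)-7-hydroxy-4-methoxy-1,8,8-trimethyl-5-(3-methylbut-2-en-1-yl)-3-(2-methylpropanoyl)bicyclo[3.3.1]non-3-ene-2,9-dione | COC1=C(C(=O)C(C)C)C(=O)[C@@]2(C)C(C)(C)[C@H](O)C[C@]1(CC=C(C)C)C2=O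
F6 | step 6 | 4-{[(2R)-3,3-dimethyloxiran-2-yl]methyl}-3,5-dimethoxy-4-(3-methylbut-2-en-1-yl)cyclohexa-2,5-dien-1-one | COC1=CC(=O)C=C(OC)C1(CC=C(C)C)C[C@H]2OC2(C)C
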